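**Retrosynthetic overview**

- The route rests on ring C. The C4 carbonyl lies between aryl carbon C4a and alkene carbon C3, and O1 sits on C8a next to C4a. This is an o-hydroxyaroyl unit joined to a two-carbon fragment (C3, C2) that carries ring B.
- Ring C is cut at C4a–C4, C4–C3 and O1–C2 in one operation. The pieces are 6-iodo-2,3-dimethoxyphenol (ring A with I on C4a and OH on C8a), carbon monoxide (C4) and 3-benzyloxy-4,5-dimethoxyphenylacetylene (C3, C2, ring B), joined under Pd catalysis.
- The iodophenol comes from 2,3-dimethoxyphenol by MOM protection, OMOM-directed ortho-lithiation/iodination and MOM removal. The alkyne comes from 3-hydroxy-4,5-dimethoxybenzaldehyde by benzylation and Ohira–Bestmann homologation.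
- Rings A and B are bought. Ring C (the pyran-4-one) is the only ring formed, in step 6. Hydrogenolysis of the 3'-O-benzyl group then gives the target.

Key step: step 6

Remark: the target has no stereocentre and no stereogenic double bond, so it is achiral and no enantiocontrol is needed.

**Route**

Step 1
Reactants: 1 2,3-dimethoxyphenol
Product: 2 1,2-dimethoxy-3-(methoxymethoxy)benzene
Conditions: MOMCl, i-Pr2NEt, CH2Cl2, 0 °C to rt
Reagents that add atoms: chloromethyl methyl ether, COCCl
Why: O-alkylation of the phenol by the reactive α-chloro ether with a hindered amine base (acetal protection) should proceed cleanly and installs the group that directs the metalation of step 2.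

Step 2
Reactants: 2 1,2-dimethoxy-3-(methoxymethoxy)benzene
Product: 4 1-iodo-3,4-dimethoxy-2-(methoxymethoxy)benzene, via aryllithium 3 (not isolated)
Conditions: n-BuLi, THF, 0 °C; then I2, THF, −78 °C to rt
Reagents that add atoms: iodine, II
Why: Directed ortho-metalation, in which the chelating OMOM group outranks OMe as director and has only one free ortho position (the other carries OMe), should place lithium next to OMOM, and the aryllithium is trapped by iodine.

Step 3
Reactants: 4 1-iodo-3,4-dimethoxy-2-(methoxymethoxy)benzene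
Product: 5 6-iodo-2,3-dimethoxyphenol
Conditions: HCl (conc., few equiv.), MeOH, 40 °C
Reagents that add atoms: none
Why: Acid-catalysed acetal exchange with methanol (MOM cleavage) should release the phenol, while the aryl iodide and the methyl ethers are inert to dilute methanolic HCl.

Step 4
Reactants: 6 3-hydroxy-4,5-dimethoxybenzaldehyde
Product: 7 3-(benzyloxy)-4,5-dimethoxybenzaldehyde
Conditions: BnBr, K2CO3, DMF, rt
Reagents that add atoms: benzyl bromide, BrCc1ccccc1
Why: Williamson ether synthesis, in which the phenoxide displaces bromide from benzyl bromide, should leave the non-enolisable aldehyde untouched.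

Step 5
Reactants: 7 3-(benzyloxy)-4,5-dimethoxybenzaldehyde
Product: 9 1-(benzyloxy)-5-ethynyl-2,3-dimethoxybenzene, via diazoalkene 8 (not isolated)
Conditions: dimethyl (1-diazo-2-oxopropyl)phosphonate, K2CO3, MeOH, 0 °C to rt
Reagents that add atoms: dimethyl (1-diazo-2-oxopropyl)phosphonate, COP(=O)(OC)C(=[N+]=[N-])C(C)=O
Why: Ohira–Bestmann (Seyferth–Gilbert) homologation, in which methanolysis of the reagent gives the diazomethylphosphonate anion that adds to the aldehyde and eliminates dimethyl phosphate to the diazoalkene, which loses N2 and rearranges by 1,2-hydrogen shift, should give the terminal alkyne under conditions that aryl ethers tolerate.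

Step 6
Reactants: 5 6-iodo-2,3-dimethoxyphenol; 9 1-(benzyloxy)-5-ethynyl-2,3-dimethoxybenzene; 10 carbon monoxide
Product: 13 3'-(benzyloxy)-4',5',7,8-tetramethoxyflavone, via o-hydroxyaryl ynone 11 (not isolated), via enaminone 12 (not isolated)
Conditions: PdCl2(dppf) (3 mol %), Et2NH (solvent), CO (20 bar), 120 °C, autoclave, no copper
Reagents that add atoms: none
Why: Oxidative addition of Pd(0) into the C–I bond of 5 and migratory insertion of CO should give an aroyl-palladium(II) species, which takes up the acetylide of 9 (formed with Et2NH) and reductively eliminates to ynone 11, forming C4a–C4 and C4–C3. Et2NH then adds in conjugate fashion to 11 to give enaminone 12, and the phenol oxygen attacks the amine-bearing carbon and expels Et2NH, forming O1–C2; the closest known reaction type is the Pd-catalysed carbonylative Sonogashira annulation of o-iodophenols with terminal alkynes to flavones. The pyran-4-one ring closes by 6-endo addition–elimination (6-endo-trig on the enaminone, formally 6-endo-dig on the ynone). No stereocentre is formed. The step needs carbonylative coupling to beat direct coupling (which leads to the 2-arylbenzofuran) and six-membered closure to beat 5-exo closure (aurone). CO pressure, the absence of copper and the electron-rich aryl group of 5, which migrates readily onto CO, should secure the first; conversion of the ynone into the enaminone, whose only electrophilic alkene carbon is C2, should secure the second, and the free OH ortho to iodine in 5 places the nucleophile for that closure.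

Step 7
Reactants: 13 3'-(benzyloxy)-4',5',7,8-tetramethoxyflavone
Product: 14 3'-hydroxy-4',5',7,8-tetramethoxyflavone
Conditions: H2 (1 atm), 10% Pd/C, EtOAc/MeOH, rt
Reagents that add atoms: none
Why: Heterogeneous Pd-catalysed hydrogenolysis should cleave the benzylic C–O bond much faster than it reduces the vinylogous-ester C2=C3 bond of the flavone at 1 atm and room temperature, and the methyl ethers are inert.

**Compound list**

1 | 2,3-dimethoxyphenol | COc1cccc(O)c1OC | starting material
2 | 1,2-dimethoxy-3-(methoxymethoxy)benzene | COCOc1cccc(OC)c1OC | intermediate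
3 | [3,4-dimethoxy-2-(methoxymethoxy)phenyl]lithium | COCOc1c([Li])ccc(OC)c1OC | intermediate (not isolated)
4 | 1-iodo-3,4-dimethoxy-2-(methoxymethoxy)benzene | COCOc1c(I)ccc(OC)c1OC | intermediate
5 | 6-iodo-2,3-dimethoxyphenol | COc1ccc(I)c(O)c1OC | intermediate
6 | 3-hydroxy-4,5-dimethoxybenzaldehyde | COc1cc(C=O)cc(O)c1OC | starting material
7 | 3-(benzyloxy)-4,5-dimethoxybenzaldehyde | COc1cc(C=O)cc(OCc2ccccc2)c1OC | intermediate
8 | 1-(benzyloxy)-5-(2-diazoethenyl)-2,3-dimethoxybenzene | COc1cc(C=C=[N+]=[N-])cc(OCc2ccccc2)c1OC | intermediate (not isolated)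
9 | 1-(benzyloxy)-5-ethynyl-2,3-dimethoxybenzene | C#Cc1cc(OC)c(OC)c(OCc2ccccc2)c1 | intermediate
10 | carbon monoxide | [C-]#[O+] | starting material
11 | 3-[3-(benzyloxy)-4,5-dimethoxyphenyl]-1-(2-hydroxy-3,4-dimethoxyphenyl)prop-2-yn-1-one | COc1ccc(C(=O)C#Cc2cc(OC)c(OC)c(OCc3ccccc3)c2)c(O)c1OC | intermediate (not isolated)
12 | (E)-3-[3-(benzyloxy)-4,5-dimethoxyphenyl]-3-(diethylamino)-1-(2-hydroxy-3,4-dimethoxyphenyl)prop-2-en-1-one (E geometry assumed; it does not affect the outcome) | COc1ccc(C(=O)/C=C(/N(CC)CC)c2cc(OC)c(OC)c(OCc3ccccc3)c2)c(O)c1OC | intermediate (not isolated)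
13 | 3'-(benzyloxy)-4',5',7,8-tetramethoxyflavone | COc1cc(-c2cc(=O)c3ccc(OC)c(OC)c3o2)cc(OCc2ccccc2)c1OC | intermediate
14 | 3'-hydroxy-4',5',7,8-tetramethoxyflavone | COc1cc(-c2cc(=O)c3ccc(OC)c(OC)c3o2)cc(O)c1OC | target

**Step count and risks**

Total step count: 7. Longest linear sequence: 5 steps (steps 1, 2, 3, 6, 7); the alkyne branch (steps 4, 5) joins at step 6.

Steps most likely to fail:

1. Step 6. The aroyl-palladium may be bypassed by direct alkyne coupling and cycloisomerisation to the benzofuran, may be captured by Et2NH to give the salicylamide (aminocarbonylation), or the ynone may close in the 5-exo mode to the aurone. The fallback sets out from 7 and comes back at 13. Aldehyde 7 is condensed with purchased 2'-hydroxy-3',4'-dimethoxyacetophenone (CC(=O)c1ccc(OC)c(OC)c1O) under Claisen–Schmidt conditions (KOH, EtOH, rt) to give the 2'-hydroxychalcone (E)-3-[3-(benzyloxy)-4,5-dimethoxyphenyl]-1-(2-hydroxy-3,4-dimethoxyphenyl)prop-2-en-1-one F1. Oxidative cyclisation of this chalcone with catalytic I2 in DMSO at about 120 °C should give 13.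

2. Step 2. Metalation may occur in part next to the outer methoxy group instead of next to OMOM, or may stay incomplete, so that iodine ends up at the wrong carbon or is not introduced. The fallback sets out from 1 and comes back at 4; the position of the halogen is fixed by an electrophilic ortho-bromination instead of by the metalation. Amine-mediated ortho-selective bromination of 1 (Br2, t-BuNH2, toluene, −70 °C) should give 6-bromo-2,3-dimethoxyphenol F2. MOM protection (MOMCl, i-Pr2NEt, CH2Cl2) gives 1-bromo-3,4-dimethoxy-2-(methoxymethoxy)benzene F3. Bromine–lithium exchange (n-BuLi, THF, −78 °C) gives the same aryllithium 3 without regiochemical ambiguity, and trapping with I2 gives 4.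

3. Step 7. Hydrogenation may run on to the C2=C3 bond of the pyranone (flavanone formation), or cleavage of the benzyl ether may stall. The fallback sets out from 6 and comes back at 14; it replaces the benzyl group by an acid-labile acetal so that no reductive step is needed.
   - MOM protection of 6 (MOMCl, i-Pr2NEt, CH2Cl2) gives 3,4-dimethoxy-5-(methoxymethoxy)benzaldehyde F4.
   - Ohira–Bestmann homologation, through the diazoalkene 5-(2-diazoethenyl)-1,2-dimethoxy-3-(methoxymethoxy)benzene F5, gives 5-ethynyl-1,2-dimethoxy-3-(methoxymethoxy)benzene F6.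
   - Carbonylative annulation of this alkyne with 5 and 10 under the conditions of step 6 passes through the ynone 3-[3,4-dimethoxy-5-(methoxymethoxy)phenyl]-1-(2-hydroxy-3,4-dimethoxyphenyl)prop-2-yn-1-one F7 and the enaminone (E)-3-(diethylamino)-3-[3,4-dimethoxy-5-(methoxymethoxy)phenyl]-1-(2-hydroxy-3,4-dimethoxyphenyl)prop-2-en-1-one F8. It should give 3'-(methoxymethoxy)-4',5',7,8-tetramethoxyflavone F9.
   - Methanolic HCl at 40 °C then releases 14.

**Further compounds**

F1 | step 6 | (E)-3-[3-(benzyloxy)-4,5-dimethoxyphenyl]-1-(2-hydroxy-3,4-dimethoxyphenyl)prop-2-en-1-one | COc1ccc(C(=O)/C=C/c2cc(OC)c(OC)c(OCc3ccccc3)c2)c(O)c1OC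
F2 | step 2 | 6-bromo-2,3-dimethoxyphenol | COc1ccc(Br)c(O)c1OC
F3 | step 2 | 1-bromo-3,4-dimethoxy-2-(methoxymethoxy)benzene | COCOc1c(Br)ccc(OC)c1OC
F4 | step 7 | 3,4-dimethoxy-5-(methoxymethoxy)benzaldehyde | COCOc1cc(C=O)cc(OC)c1OC
F5 | step 7 | 5-(2-diazoethenyl)-1,2-dimethoxy-3-(methoxymethoxy)benzene | COCOc1cc(C=C=[N+]=[N-])cc(OC)c1OC
F6 | step 7 | 5-ethynyl-1,2-dimethoxy-3-(methoxymethoxy)benzene | C#Cc1cc(OC)c(OC)c(OCOC)c1
F7 | step 7 | 3-[3,4-dimethoxy-5-(methoxymethoxy)phenyl]-1-(2-hydroxy-3,4-dimethoxyphenyl)prop-2-yn-1-one | COc1ccc(C(=O)C#Cc2cc(OC)c(OC)c(OCOC)c2)c(O)c1OC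
F8 | step 7 | (E)-3-(diethylamino)-3-[3,4-dimethoxy-5-(methoxymethoxy)phenyl]-1-(2-hydroxy-3,4-dimethoxyphenyl)prop-2-en-1-one | COc1ccc(C(=O)/C=C(/N(CC)CC)c2cc(OC)c(OC)c(OCOC)c2)c(O)c1OC
F9 | step 7 | 3'-(methoxymethoxy)-4',5',7,8-tetramethoxyflavone | COCOc1cc(-c2cc(=O)c3ccc(OC)c(OC)c3o2)cc(OC)c1OC
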